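Cuts: after the two O–Si bonds, the C2–C3 bond of ring C is cut first. Then follow C3–C4 (acylation of diazomethane), C4–C4a (ortho-formylation), O1–C2 (benzylation), the two C–CH3 bonds of the carbinol (Grignard) and C8–CH2 (hydroarylation of acrylic acid).
Enabling feature: C2 is benzylic and bound to O1, so C2 with its phenyl group is the CH2Ph of a benzyl ether on C8a. C3, alpha to the C4 ketone, can be a carbene carbon placed to close the six-membered path C3–C4–C4a–C8a–O1–C2.
Forward order: ring A is bought as phloroglucinol. A temporary lactone ring ties the C8 chain to the future O1 and so tells the three oxygens apart (O1 masked, C5–O silylated, C7–O methylated). The lactone is opened, C4 and C3 are added, and ring C closes in the last step but one.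
Stereochemistry: the single stereocentre C2 (S) comes from the chiral catalyst Rh2(PTTL)4, which picks one of the two enantiotopic benzylic hydrogens. The final desilylation is acidic, so retro-oxa-Michael opening cannot erode it.

Key step: step 10

Assumption: the sense of induction of Rh2(PTTL)4 with this diazoketone cannot be predicted with certainty, and the enantiomer that gives 2S is meant. The first run shows which one that is, and either is available from the corresponding tert-leucine.

Step 1
Reactants: 1 phloroglucinol; 2 acrylic acid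
Product: 3 5,7-dihydroxychroman-2-one (5,7-dihydroxy-3,4-dihydrocoumarin)
Conditions: Amberlyst-15, toluene, reflux, Dean–Stark
Reagents that add atoms: acrylic acid (2), C=CC(=O)O
Why: Acid-catalysed hydroarylation of acrylic acid (Friedel–Crafts conjugate alkylation) by the very electron-rich ring, followed by lactonisation onto the neighbouring phenol, is a known entry to 3,4-dihydrocoumarins, and the threefold symmetry of 1 leaves no regiochemical choice.

Step 2
Reactants: 3 5,7-dihydroxychroman-2-one
Product: 4 5-hydroxy-7-(triisopropylsilyloxy)chroman-2-one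
Conditions: TIPSCl (1 equiv), imidazole, DMF, 0 °C
Reagents that add atoms: triisopropylsilyl chloride, CC(C)[Si](Cl)(C(C)C)C(C)C
Why: Kinetic silylation of the less hindered phenol should go to O7, because the C7 hydroxyl is flanked by two C–H positions whereas the C5 hydroxyl sits next to the C4 methylene, and the bulky TIPS group later withstands carbonate, Grignard reagent and buffered oxidant.

Step 3
Reactants: 4 5-hydroxy-7-(triisopropylsilyloxy)chroman-2-one
Product: 5 5-methoxy-7-(triisopropylsilyloxy)chroman-2-one
Conditions: MeI, K2CO3, dry acetone, 40 °C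
Reagents that add atoms: iodomethane, CI
Why: Williamson methylation of the only remaining phenol runs under anhydrous, weakly basic conditions that leave the aryl lactone and the TIPS ether untouched.

Step 4
Reactants: 5 5-methoxy-7-(triisopropylsilyloxy)chroman-2-one; 6 methylmagnesium bromide
Product: 7 2-(3-hydroxy-3-methylbutyl)-3-methoxy-5-(triisopropylsilyloxy)phenol
Conditions: MeMgBr (3 equiv), THF, 0 °C to rt; sat. aq NH4Cl
Reagents that add atoms: methylmagnesium bromide (6), C[Mg]Br (two methyl groups)
Why: Double Grignard addition to the aryl lactone (the first addition expels the phenoxide, the resulting methyl ketone takes the second) is the classical opening of dihydrocoumarins to 2-(3-hydroxy-3-methylbutyl)phenols, frees only the oxygen that becomes O1, and the neutral quench avoids acid-catalysed closure to the 2,2-dimethylchroman.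

Step 5
Reactants: 7 2-(3-hydroxy-3-methylbutyl)-3-methoxy-5-(triisopropylsilyloxy)phenol
Product: 8 2-hydroxy-3-(3-hydroxy-3-methylbutyl)-4-methoxy-6-(triisopropylsilyloxy)benzaldehyde
Conditions: MgCl2, Et3N, (CH2O)n, MeCN, reflux; cold 1 M HCl
Reagents that add atoms: formaldehyde (as paraformaldehyde), C=O
Why: In the Casnati–Skattebøl ortho-formylation the magnesium phenoxide delivers formaldehyde only ortho to the free phenol and a second formaldehyde oxidises the salicyl alcohol by hydride transfer, and since the other ortho position carries the chain, the future C4 enters at C4a and not at C6.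

Step 6
Reactants: 8 2-hydroxy-3-(3-hydroxy-3-methylbutyl)-4-methoxy-6-(triisopropylsilyloxy)benzaldehyde; 9 benzyl bromide
Product: 10 2-(benzyloxy)-3-(3-hydroxy-3-methylbutyl)-4-methoxy-6-(triisopropylsilyloxy)benzaldehyde
Conditions: BnBr, K2CO3, DMF, rt to 40 °C
Reagents that add atoms: benzyl bromide (9), BrCc1ccccc1
Why: In this Williamson etherification carbonate deprotonates only the chelated phenol and not the tertiary alcohol, so the CH2Ph unit that becomes C2 with its phenyl group is placed on O1 while the TIPS ether holds.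

Step 7
Reactants: 10 2-(benzyloxy)-3-(3-hydroxy-3-methylbutyl)-4-methoxy-6-(triisopropylsilyloxy)benzaldehyde
Product: 11 2-(benzyloxy)-4-methoxy-3-[3-methyl-3-(triethylsilyloxy)butyl]-6-(triisopropylsilyloxy)benzaldehyde
Conditions: TESOTf, 2,6-lutidine, CH2Cl2, −78 to 0 °C
Reagents that add atoms: triethylsilyl trifluoromethanesulfonate, CC[Si](CC)(CC)OS(=O)(=O)C(F)(F)F
Why: Silyl triflate with a hindered pyridine base is the standard silylation of tertiary alcohols, the non-enolisable aldehyde returns unchanged on aqueous work-up, and the free O–H that would spoil acid activation and trap the carbene is removed.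

Step 8
Reactants: 11 2-(benzyloxy)-4-methoxy-3-[3-methyl-3-(triethylsilyloxy)butyl]-6-(triisopropylsilyloxy)benzaldehyde
Product: 12 2-(benzyloxy)-4-methoxy-3-[3-methyl-3-(triethylsilyloxy)butyl]-6-(triisopropylsilyloxy)benzoic acid
Conditions: NaClO2, NaH2PO4, 2-methyl-2-butene (large excess), t-BuOH/THF/H2O, 0 °C to rt
Reagents that add atoms: sodium chlorite, [Na+].[O-]Cl=O (one oxygen)
Why: The Pinnick oxidation converts hindered, electron-rich benzaldehydes into acids in a mildly acidic buffer that both silyl ethers tolerate, and the alkene scavenger takes up hypochlorous acid before it can chlorinate C6.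

Step 9
Reactants: 12 2-(benzyloxy)-4-methoxy-3-[3-methyl-3-(triethylsilyloxy)butyl]-6-(triisopropylsilyloxy)benzoic acid
Product: 14 1-{2-(benzyloxy)-4-methoxy-3-[3-methyl-3-(triethylsilyloxy)butyl]-6-(triisopropylsilyloxy)phenyl}-2-diazoethan-1-one, via acid chloride 13 (not isolated)
Conditions: Me2C=C(Cl)NMe2, CH2Cl2, 0 °C to rt; then CH2N2 (excess, distilled in Et2O from N-methyl-N-nitroso-p-toluenesulfonamide/KOH), 0 °C
Reagents that add atoms: diazomethane, C=[N+]=[N-]; 1-chloro-N,N,2-trimethylprop-1-en-1-amine, CC(C)=C(Cl)N(C)C (chlorine of 13 only)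
Why: The chloroenamine makes the acid chloride under neutral, HCl-free conditions that spare the silyl ethers, and acylation of diazomethane (first stage of the Arndt–Eistert sequence) works for 2,6-dioxygenated benzoyl chlorides, with the excess reagent scavenging the HCl set free.

Step 10
Reactants: 14 1-{2-(benzyloxy)-4-methoxy-3-[3-methyl-3-(triethylsilyloxy)butyl]-6-(triisopropylsilyloxy)phenyl}-2-diazoethan-1-one
Product: 15 (2S)-7-methoxy-8-[3-methyl-3-(triethylsilyloxy)butyl]-2-phenyl-5-(triisopropylsilyloxy)chroman-4-one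
Conditions: dirhodium tetrakis[N-phthaloyl-tert-leucinate], Rh2(PTTL)4 (1 mol %) of the handedness that delivers the 2S chromanone, toluene, 4 Å MS, 0 °C, slow addition of 14 at high dilution
Reagents that add atoms: none
Why: Rh2(PTTL)4 expels N2 from 14, and the electrophilic rhodium carbene at C3 takes up one benzylic C–H bond of the C8a benzyl ether through a concerted but asynchronous three-centre transition state with hydride-transfer character, which forms C2–C3 and releases the catalyst. The closest known reaction type is the dirhodium-carboxylate-catalysed C–H insertion of ortho-alkoxyaryl diazoketones next to the ether oxygen, which gives chroman-4-ones, and phthalimide-protected amino acid ligands of this family already tell apart the two hydrogens of aryl benzyl ethers in the related closure to 2-aryl-2,3-dihydrobenzofurans. Ring C closes as a 1,6-insertion, the six ring atoms being C3, C4, C4a, C8a, O1 and C2. The new stereocentre C2 is controlled by the catalyst alone, whose four N-phthaloyl-tert-leucinate ligands wall in the carbene so that only one of the two enantiotopic hydrogens can reach it, the ligand enantiomer being chosen so that this is the one that leads to 2S. The selectivity needed is insertion over attack of the carbene on O1 (five-membered oxonium ylide, then 1,2-benzyl shift to a 2-benzylbenzofuran-3-one), and it is secured by the double activation of the C–H bond by O1 and phenyl, by the low nucleophilicity of an aryl ether oxygen crowded between the C8 chain and the acyl group, and by the choice of a rhodium carboxylate rather than copper. The other ortho oxygen is buried under the triisopropylsilyl group and the side-chain ether carbon is quaternary, so no second activated C–H bond, free O–H or accessible lone pair lies within reach.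

Step 11
Reactants: 15 (2S)-7-methoxy-8-[3-methyl-3-(triethylsilyloxy)butyl]-2-phenyl-5-(triisopropylsilyloxy)chroman-4-one
Product: 16 (2S)-5-hydroxy-8-(3-hydroxy-3-methylbutyl)-7-methoxy-2-phenylchroman-4-one
Conditions: HF·pyridine, extra pyridine, THF, 0 °C to rt
Reagents that add atoms: none
Why: Fluoride-driven Si–O cleavage removes the tertiary TES ether and the carbonyl-activated aryl TIPS ether together, the acidic medium keeps the C5 phenol protonated so that retro-oxa-Michael opening to the chalcone cannot racemise C2, and dilution with pyridine and THF prevents ionisation of the tertiary alcohol.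

Compound list
1 | phloroglucinol | Oc1cc(O)cc(O)c1 | starting material
2 | acrylic acid | C=CC(=O)O | starting material
3 | 5,7-dihydroxychroman-2-one | O=C1CCc2c(O)cc(O)cc2O1 | intermediate
4 | 5-hydroxy-7-(triisopropylsilyloxy)chroman-2-one | O=C1CCc2c(O)cc(O[Si](C(C)C)(C(C)C)C(C)C)cc2O1 | intermediate
5 | 5-methoxy-7-(triisopropylsilyloxy)chroman-2-one | O=C1CCc2c(OC)cc(O[Si](C(C)C)(C(C)C)C(C)C)cc2O1 | intermediate
6 | methylmagnesium bromide | C[Mg]Br | starting material
7 | 2-(3-hydroxy-3-methylbutyl)-3-methoxy-5-(triisopropylsilyloxy)phenol | CC(C)(O)CCc1c(O)cc(O[Si](C(C)C)(C(C)C)C(C)C)cc1OC | intermediate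
8 | 2-hydroxy-3-(3-hydroxy-3-methylbutyl)-4-methoxy-6-(triisopropylsilyloxy)benzaldehyde | CC(C)(O)CCc1c(O)c(C=O)c(O[Si](C(C)C)(C(C)C)C(C)C)cc1OC | intermediate
9 | benzyl bromide | BrCc1ccccc1 | starting material
10 | 2-(benzyloxy)-3-(3-hydroxy-3-methylbutyl)-4-methoxy-6-(triisopropylsilyloxy)benzaldehyde | CC(C)(O)CCc1c(OCc2ccccc2)c(C=O)c(O[Si](C(C)C)(C(C)C)C(C)C)cc1OC | intermediate
11 | 2-(benzyloxy)-4-methoxy-3-[3-methyl-3-(triethylsilyloxy)butyl]-6-(triisopropylsilyloxy)benzaldehyde | CC[Si](CC)(CC)OC(C)(C)CCc1c(OCc2ccccc2)c(C=O)c(O[Si](C(C)C)(C(C)C)C(C)C)cc1OC | intermediate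
12 | 2-(benzyloxy)-4-methoxy-3-[3-methyl-3-(triethylsilyloxy)butyl]-6-(triisopropylsilyloxy)benzoic acid | CC[Si](CC)(CC)OC(C)(C)CCc1c(OCc2ccccc2)c(C(=O)O)c(O[Si](C(C)C)(C(C)C)C(C)C)cc1OC | intermediate
13 | 2-(benzyloxy)-4-methoxy-3-[3-methyl-3-(triethylsilyloxy)butyl]-6-(triisopropylsilyloxy)benzoyl chloride | CC[Si](CC)(CC)OC(C)(C)CCc1c(OCc2ccccc2)c(C(=O)Cl)c(O[Si](C(C)C)(C(C)C)C(C)C)cc1OC | intermediate
14 | 1-{2-(benzyloxy)-4-methoxy-3-[3-methyl-3-(triethylsilyloxy)butyl]-6-(triisopropylsilyloxy)phenyl}-2-diazoethan-1-one | CC[Si](CC)(CC)OC(C)(C)CCc1c(OCc2ccccc2)c(C(=O)C=[N+]=[N-])c(O[Si](C(C)C)(C(C)C)C(C)C)cc1OC | intermediate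
15 | (2S)-7-methoxy-8-[3-methyl-3-(triethylsilyloxy)butyl]-2-phenyl-5-(triisopropylsilyloxy)chroman-4-one | CC[Si](CC)(CC)OC(C)(C)CCc1c(OC)cc(O[Si](C(C)C)(C(C)C)C(C)C)c2c1O[C@H](c1ccccc1)CC2=O | intermediate
16 | (2S)-5-hydroxy-8-(3-hydroxy-3-methylbutyl)-7-methoxy-2-phenylchroman-4-one | COc1cc(O)c2c(c1CCC(C)(C)O)O[C@H](c1ccccc1)CC2=O | target

Total step count: 11. Longest linear sequence: 11 (from phloroglucinol).

Steps most likely to fail

**Step 10.** The carbene may be intercepted by the lone pair of O1 (ylide formation followed by benzyl migration). It may also dimerise, or discriminate poorly between the two enantiotopic hydrogens. The fallback forms the C2–phenyl bond instead of C2–C3 and relies on the known asymmetric conjugate addition of arylboronic acids to chromones.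
- It sets out from 8. Excess ethynylmagnesium bromide (HC≡CMgBr, THF, 0 °C) adds to the aldehyde to give 2-(1-hydroxyprop-2-yn-1-yl)-6-(3-hydroxy-3-methylbutyl)-5-methoxy-3-(triisopropylsilyloxy)phenol F1.
- MnO2 in CH2Cl2 oxidises F1 to 1-[2-hydroxy-3-(3-hydroxy-3-methylbutyl)-4-methoxy-6-(triisopropylsilyloxy)phenyl]prop-2-yn-1-one F2.
- Diethylamine in ethanol adds to the ynone and is displaced by the phenol in a 6-endo closure, giving 8-(3-hydroxy-3-methylbutyl)-7-methoxy-5-(triisopropylsilyloxy)-4H-chromen-4-one F3.
- TESOTf and 2,6-lutidine give 7-methoxy-8-[3-methyl-3-(triethylsilyloxy)butyl]-5-(triisopropylsilyloxy)-4H-chromen-4-one F4.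
- 1,4-Addition of phenylboronic acid follows ([RhCl(C2H4)2]2, a chiral bicyclo[2.2.2]octadiene ligand of the hand that leads to 2S, toluene/H2O). This brings the sequence back to the route at 15.

**Step 2.** Site selectivity between the two phenols may be poor, or double silylation may compete. The fallback sets the oxygen pattern by chelation and symmetry instead of sterics.
- It sets out from 1. Vilsmeier–Haack formylation (POCl3, DMF) gives 2,4,6-trihydroxybenzaldehyde F5.
- Only the C4 hydroxyl is free of a hydrogen bond to the aldehyde, and it takes TIPSCl/imidazole to give 2,6-dihydroxy-4-(triisopropylsilyloxy)benzaldehyde F6.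
- Mitsunobu methylation (MeOH, PPh3, DIAD) of one of the two equivalent chelated phenols gives 2-hydroxy-6-methoxy-4-(triisopropylsilyloxy)benzaldehyde F7.
- Wittig olefination with Ph3P=CHCO2Et in hot toluene gives ethyl (E)-3-[2-hydroxy-6-methoxy-4-(triisopropylsilyloxy)phenyl]prop-2-enoate F8.
- Hydrogenation (H2, Pd/C, EtOAc) gives ethyl 3-[2-hydroxy-6-methoxy-4-(triisopropylsilyloxy)phenyl]propanoate F9.
- Excess 6 converts the ester into the tertiary alcohol, rejoining the route at 7.

**Step 9.** Three things may go wrong: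
- protodecarboxylation or silyl loss when the crowded, electron-rich acid is activated;
- slow acylation of diazomethane by the hindered acid chloride;
- hydrochlorination of the diazoketone.

The fallback avoids the acid altogether and installs the diazo group by diazo transfer onto a methyl ketone.
- It sets out from 11. Addition of 6 (THF, −78 to 0 °C) gives racemic 1-{2-(benzyloxy)-4-methoxy-3-[3-methyl-3-(triethylsilyloxy)butyl]-6-(triisopropylsilyloxy)phenyl}ethan-1-ol F10, whose carbinol centre is erased at once.
- Dess–Martin oxidation gives 1-{2-(benzyloxy)-4-methoxy-3-[3-methyl-3-(triethylsilyloxy)butyl]-6-(triisopropylsilyloxy)phenyl}ethan-1-one F11.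
- LiN(SiMe3)2 and CF3CO2CH2CF3 at −78 °C give 4,4,4-trifluoro-1-{2-(benzyloxy)-4-methoxy-3-[3-methyl-3-(triethylsilyloxy)butyl]-6-(triisopropylsilyloxy)phenyl}butane-1,3-dione F12.
- Methanesulfonyl azide with Et3N and water in MeCN effects the detrifluoroacetylative diazo transfer, returning to the route at 14.

Further compounds
F1 | step 10 | 2-(1-hydroxyprop-2-yn-1-yl)-6-(3-hydroxy-3-methylbutyl)-5-methoxy-3-(triisopropylsilyloxy)phenol | CC(C)(O)CCc1c(O)c(C(O)C#C)c(O[Si](C(C)C)(C(C)C)C(C)C)cc1OC
F2 | step 10 | 1-[2-hydroxy-3-(3-hydroxy-3-methylbutyl)-4-methoxy-6-(triisopropylsilyloxy)phenyl]prop-2-yn-1-one | CC(C)(O)CCc1c(O)c(C(=O)C#C)c(O[Si](C(C)C)(C(C)C)C(C)C)cc1OC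
F3 | step 10 | 8-(3-hydroxy-3-methylbutyl)-7-methoxy-5-(triisopropylsilyloxy)-4H-chromen-4-one | CC(C)(O)CCc1c(OC)cc(O[Si](C(C)C)(C(C)C)C(C)C)c2c1OC=CC2=O
F4 | step 10 | 7-methoxy-8-[3-methyl-3-(triethylsilyloxy)butyl]-5-(triisopropylsilyloxy)-4H-chromen-4-one | CC[Si](CC)(CC)OC(C)(C)CCc1c(OC)cc(O[Si](C(C)C)(C(C)C)C(C)C)c2c1OC=CC2=O
F5 | step 2 | 2,4,6-trihydroxybenzaldehyde | O=Cc1c(O)cc(O)cc1O
F6 | step 2 | 2,6-dihydroxy-4-(triisopropylsilyloxy)benzaldehyde | O=Cc1c(O)cc(O[Si](C(C)C)(C(C)C)C(C)C)cc1O
F7 | step 2 | 2-hydroxy-6-methoxy-4-(triisopropylsilyloxy)benzaldehyde | O=Cc1c(O)cc(O[Si](C(C)C)(C(C)C)C(C)C)cc1OC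
F8 | step 2 | ethyl (E)-3-[2-hydroxy-6-methoxy-4-(triisopropylsilyloxy)phenyl]prop-2-enoate | CCOC(=O)/C=C/c1c(O)cc(O[Si](C(C)C)(C(C)C)C(C)C)cc1OC
F9 | step 2 | ethyl 3-[2-hydroxy-6-methoxy-4-(triisopropylsilyloxy)phenyl]propanoate | CCOC(=O)CCc1c(O)cc(O[Si](C(C)C)(C(C)C)C(C)C)cc1OC
F10 | step 9 | 1-{2-(benzyloxy)-4-methoxy-3-[3-methyl-3-(triethylsilyloxy)butyl]-6-(triisopropylsilyloxy)phenyl}ethan-1-ol (racemic) | CC[Si](CC)(CC)OC(C)(C)CCc1c(OCc2ccccc2)c(C(C)O)c(O[Si](C(C)C)(C(C)C)C(C)C)cc1OC
F11 | step 9 | 1-{2-(benzyloxy)-4-methoxy-3-[3-methyl-3-(triethylsilyloxy)butyl]-6-(triisopropylsilyloxy)phenyl}ethan-1-one | CC[Si](CC)(CC)OC(C)(C)CCc1c(OCc2ccccc2)c(C(C)=O)c(O[Si](C(C)C)(C(C)C)C(C)C)cc1OC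
F12 | step 9 | 4,4,4-trifluoro-1-{2-(benzyloxy)-4-methoxy-3-[3-methyl-3-(triethylsilyloxy)butyl]-6-(triisopropylsilyloxy)phenyl}butane-1,3-dione | CC[Si](CC)(CC)OC(C)(C)CCc1c(OCc2ccccc2)c(C(=O)CC(=O)C(F)(F)F)c(O[Si](C(C)C)(C(C)C)C(C)C)cc1OC
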